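Take one unit of charged starting material, the limiting reagent, and book every entry below as a fraction of that unit.

all flasks: starting material 5.0 × 10⁻⁴ M; free enzyme 0.050 µM; time 1.0 min

| flask | temperature | remark |
|---|---|---|
| south-west | 37 °C |  |
| south-east |  | at −23 °C until 12 s, from then on at 37 °C |
| west | −23 °C |  |
| east | 7 °C |  |

    free enzyme → unfolded enzyme (k1 = 0.0018 s⁻¹, Ea1 = 223 kJ mol⁻¹)
    starting material + free enzyme ⇌ complex (K2 = 690 L mol⁻¹, k2 = 2.6 × 10⁷ L mol⁻¹ s⁻¹, Ea2 = 15.0 kJ mol⁻¹, ΔH2 = −22.0 kJ mol⁻¹)
    complex → free enzyme + target (k3 = 260 s⁻¹, Ea3 = 48.0 kJ mol⁻¹)
    starting material + target → side product (k4 = 1.7 L mol⁻¹ s⁻¹, Ea4 = 54.0 kJ mol⁻¹)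
    free enzyme + target → free enzyme + over-reaction product (k5 = 1.0 × 10⁶ L mol⁻¹ s⁻¹, Ea5 = 12.0 kJ mol⁻¹)
    (constants at 37 °C)

- a species is counted by the starting material in it: one side product counts as two
- all constants are for 37 °C and move with temperature by the activation energies and enthalpies

1. the best flask by share of target in all that became target or side product or over-reaction product; "all alike" if 1.5 percentage points covers them all (south-west / south-east / west / east / all alike)
2. share of target in all that became target or side product or over-reaction product, south-west
3. share of target in all that became target or side product or over-reaction product, south-east
4. share of target in all that became target or side product or over-reaction product, west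
5. share of target in all that became target or side product or over-reaction product, east

Open the ledger on west, and strike the first entry: complex can hold 1.00 × 10⁻⁴ of the charge at the very most. Now cool the constants. From the hottest flask to west, the turnover constant (complex to free enzyme and target) falls by a factor of 87 to 2.99 s⁻¹, and the over-reaction constant falls by a factor of 3.1 to 3.28 × 10⁵ L mol⁻¹ s⁻¹. The binding constant rises to 5340 L mol⁻¹. In west, complex loses starting material at 1210 s⁻¹, faster than it turns over, so treat binding as a rapid pre-equilibrium. Complex then stands at 2.67 per free enzyme, and the second entry, the turnover through complex in 1.0 min, comes to 0.0131 of the charge.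

Split that entry by dividing the rate of over-reaction by the rate of turnover. Free enzyme cancels and time is gone, which leaves the ratio of target to starting material set against a single number, turnover constant times binding constant over over-reaction constant; for west that number is 0.0488. Call it the ceiling ratio: target per starting material at which over-reaction consumes target as fast as turnover makes it. With the starting material of west near unity, integrate over turnover instead of time. Target is the ceiling ratio times one minus the exponential of minus turnover over ceiling, which books 0.0115 as target and 0.00160 as over-reaction product.

The side-product entry, counted as two, is 0.00251 of the over-reaction entry, and unfolding, with the whole enzyme reckoned as free, takes 1.06 × 10⁻¹⁰ of the enzyme, so strike both. Close the west books at a share of 87.7%.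

South-west has the higher ceiling, 0.179, but its turnover estimate of 0.400 spends 2.23 ceilings against 0.268 in west. A turnover of that size takes starting material well off unity, so these books do not hold for south-west; commit to the order, not to a south-west figure: west above south-west.

The forecast names west and gives south-west 36.3% (34% to 39%), south-east 43% (40% to 46%), west 87.5% (85% to 90%) and east 62.5% (59% to 66%). Its ground for west is that “this loss over the minute is small, even though little target is made”. My west figure is 87.7%, inside its range.

The simulation ranks west first, with south-west 36.2%, south-east 43.0%, west 87.6% and east 62.3%. West ends with target at 1.14% and over-reaction product at 0.161%, against the ledger's 0.0115 and 0.00160. Now charge the west flask with 3.0 × 10⁻⁸ M of free enzyme. The ceiling ratio has no free-enzyme term and stays 0.0488, while turnover scales to 0.00784, so the ledger books a share of 92.4%. That neighbour flask keeps 99.2% of its starting material unbound and gives a share of 92.3%.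

Its constants were set for the occasion; what happens was integrated by code.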